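## Retrosynthetic overview

1. Target acid 31 ⇐ allyl ester 30 (Pd deallylation) ⇐ cyclopentanol 29, by a regiospecific syn-dehydration that creates the ring C=C last.
2. Both rings form in one step: a thermal intramolecular Diels–Alder reaction (IMDA) of linear pentaenoate 27 makes the cyclohexene (bonds C3–C7 and C2–C10) and closes the five-membered ring, trans-fused, setting four stereocentres.
3. 27 ⇐ C3 aldehyde 23 + stabilised ylide; the phenyl-tetraene arm ⇐ three Wittig homologations and a benzyl HWE from C7 aldehyde 12.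
4. The C4–C6 stereotriad ⇐ catalytic (E)-crotylboration of (S)-aldehyde 7 (Felkin-matched).
5. First stereocentre ⇐ lipase desymmetrisation of achiral 2-methylpropane-1,3-diol.

Assumption 1: "C1–C14" is the open-chain numbering (C1 = carboxyl carbon). In the target, indene C1/C2/C3/C3a/C4/C5/C6/C7/C7a = chain C6/C5/C4/C3/C2/C10/C9/C8/C7.
Assumption 2: the lipase gives the (S)-monoacetate, as I recall for Pseudomonas fluorescens lipase with vinyl acetate. If the sense is opposite, the same aldehyde 7 is reached by hydrolysing the diacetate with the same lipase instead.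

## Route

Step 1
Reactants: 1 2-methylpropane-1,3-diol; 2 vinyl acetate
Product: 3 (S)-3-hydroxy-2-methylpropyl acetate
Conditions: Pseudomonas fluorescens lipase (Amano AK), vinyl acetate (3 equiv), CHCl3, 25 °C; stop at ca. 35% diacetate
Reagents that add atoms: vinyl acetate, CC(=O)OC=C
Why: Lipase-catalysed enantiotopic-group-selective transesterification sets the first stereocentre (chain C4), and over-acylation of the minor enantiomer raises the ee.

Step 2
Reactants: 3; 4 tert-butyldimethylsilyl chloride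
Product: 5 (R)-3-[(tert-butyldimethylsilyl)oxy]-2-methylpropyl acetate
Conditions: TBSCl, imidazole, DMF, 0 °C → rt
Reagents that add atoms: TBSCl, CC(C)(C)[Si](C)(C)Cl
Why: Standard silylation of the free primary alcohol differentiates the two arms permanently.

Step 3
Reactants: 5
Product: 6 (R)-3-[(tert-butyldimethylsilyl)oxy]-2-methylpropan-1-ol
Conditions: K2CO3, MeOH, 0 °C
Reagents that add atoms: none
Why: Mild methanolysis removes only the acetate; at 0 °C 1,3-silyl migration (which would racemise) is not expected.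

Step 4
Reactants: 6
Product: 7 (S)-3-[(tert-butyldimethylsilyl)oxy]-2-methylpropanal
Conditions: (COCl)2, DMSO, CH2Cl2, −78 °C; i-Pr2NEt, −78 → −30 °C; used crude at once
Reagents that add atoms: none
Why: Swern oxidation with a hindered base at low temperature gives the α-methyl aldehyde without epimerisation.

Step 5
Reactants: 7; 8 (E)-crotylboronic acid pinacol ester
Product: 9 (2S,3S,4S)-1-[(tert-butyldimethylsilyl)oxy]-2,4-dimethylhex-5-en-3-ol (2,3-syn, 3,4-anti)
Conditions: 8 (1.3 equiv), (S)-TRIP (5 mol %), 4 Å MS, PhMe, −30 °C; aq. NaHCO3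
Reagents that add atoms: (E)-crotylBpin, C/C=C/CB1OC(C)(C)C(C)(C)O1
Why: Chiral-phosphoric-acid-catalysed crotylboration through a chair Zimmerman–Traxler transition state: the (E)-boronate gives the 5,6-anti relationship, and catalyst-directed Si-face attack coincides with Felkin–Anh addition to give 4,5-syn.

Step 6
Reactants: 9; 10 tert-butyldimethylsilyl triflate
Product: 11 (3S,4S,5S)-4,6-bis[(tert-butyldimethylsilyl)oxy]-3,5-dimethylhex-1-ene
Conditions: TBSOTf, 2,6-lutidine, CH2Cl2, −78 → 0 °C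
Reagents that add atoms: TBSOTf, CC(C)(C)[Si](C)(C)OS(=O)(=O)C(F)(F)F
Why: Silyl triflate protects the hindered secondary alcohol; this group becomes the later leaving-group site at C5.

Step 7
Reactants: 11
Product: 12 (2R,3R,4S)-3,5-bis[(tert-butyldimethylsilyl)oxy]-2,4-dimethylpentanal
Conditions: O3, CH2Cl2, −78 °C; PPh3, → rt
Reagents that add atoms: ozone, [O-][O+]=O
Why: Ozonolysis with reductive work-up cleaves the terminal vinyl group to the C7 aldehyde; the silyl ethers are inert.

Step 8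
Reactants: 12; 13 ethyl 2-(triphenylphosphoranylidene)propanoate
Product: 14 ethyl (2E,4S,5S,6S)-5,7-bis[(tert-butyldimethylsilyl)oxy]-2,4,6-trimethylhept-2-enoate
Conditions: 13 (1.5 equiv), CH2Cl2, 40 °C
Reagents that add atoms: ylide 13, CCOC(=O)C(C)=P(c1ccccc1)(c1ccccc1)c1ccccc1
Why: Wittig reaction with a stabilised ylide under neutral conditions gives the (E)-trisubstituted C7=C8 alkene without epimerising C6.

Step 9
Reactants: 14
Product: 15 (2E,4S,5S,6S)-5,7-bis[(tert-butyldimethylsilyl)oxy]-2,4,6-trimethylhept-2-en-1-ol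
Conditions: DIBAL-H (2.5 equiv), CH2Cl2, −78 °C; Rochelle salt
Reagents that add atoms: none
Why: 1,2-Reduction of the enoate to the allylic alcohol.

Step 10
Reactants: 15
Product: 16 (2E,4S,5S,6S)-5,7-bis[(tert-butyldimethylsilyl)oxy]-2,4,6-trimethylhept-2-enal
Conditions: activated MnO2, CH2Cl2, rt
Reagents that add atoms: none
Why: Chemoselective allylic oxidation with no E/Z erosion.

Step 11
Reactants: 16; 17 2-(triphenylphosphoranylidene)propanal
Product: 18 (2E,4E,6S,7S,8S)-7,9-bis[(tert-butyldimethylsilyl)oxy]-2,4,6,8-tetramethylnona-2,4-dienal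
Conditions: 17 (2 equiv), PhMe, 100 °C
Reagents that add atoms: ylide 17, CC(C=O)=P(c1ccccc1)(c1ccccc1)c1ccccc1
Why: Wittig homologation with the formyl-stabilised ylide is E-selective, and the more conjugated, hindered product resists a second addition.

Step 12
Reactants: 18; 17 2-(triphenylphosphoranylidene)propanal
Product: 19 (2E,4E,6E,8S,9S,10S)-9,11-bis[(tert-butyldimethylsilyl)oxy]-2,4,6,8,10-pentamethylundeca-2,4,6-trienal
Conditions: 17 (2.5 equiv), PhMe, 110 °C, dark
Reagents that add atoms: ylide 17, CC(C=O)=P(c1ccccc1)(c1ccccc1)c1ccccc1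
Why: A second identical Wittig homologation installs C11=C12 with E geometry.

Step 13
Reactants: 19; 20 diethyl benzylphosphonate
Product: 21 [(1E,3E,5E,7E,9S,10S,11S)-10,12-bis[(tert-butyldimethylsilyl)oxy]-3,5,7,9,11-pentamethyldodeca-1,3,5,7-tetraen-1-yl]benzene
Conditions: 20, NaH, THF, 0 °C → rt, dark
Reagents that add atoms: diethyl benzylphosphonate, CCOP(=O)(Cc1ccccc1)OCC
Why: Horner–Wadsworth–Emmons olefination with a benzylphosphonate gives the (E)-styryl terminus.

Step 14
Reactants: 21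
Product: 22 (2S,3S,4S,5E,7E,9E,11E)-3-[(tert-butyldimethylsilyl)oxy]-2,4,6,8,10-pentamethyl-12-phenyldodeca-5,7,9,11-tetraen-1-ol
Conditions: HF·pyridine, pyridine, THF, 0 °C → rt, dark
Reagents that add atoms: none
Why: Buffered HF removes the unhindered primary TBS ether selectively; the doubly flanked secondary TBS ether and the tetraene survive.

Step 15
Reactants: 22
Product: 23 (2R,3S,4S,5E,7E,9E,11E)-3-[(tert-butyldimethylsilyl)oxy]-2,4,6,8,10-pentamethyl-12-phenyldodeca-5,7,9,11-tetraenal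
Conditions: Dess–Martin periodinane, NaHCO3, CH2Cl2, 0 °C; used at once
Reagents that add atoms: none
Why: Buffered Dess–Martin oxidation gives the C3 aldehyde without touching the polyene or epimerising C4.

Step 16
Reactants: 24 allyl (triphenylphosphoranylidene)acetate; 25 iodomethane
Product: 26 allyl 2-(triphenylphosphoranylidene)propanoate
Conditions: MeI, EtOAc, rt (salt precipitates); then 1 M NaOH, CH2Cl2
Reagents that add atoms: iodomethane, CI
Why: C-Alkylation of a stabilised ylide followed by deprotonation gives the α-methyl ylide; precipitation of the salt limits transylidation.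

Step 17
Reactants: 23; 26
Product: 27 allyl (2E,4S,5S,6S,7E,9E,11E,13E)-5-[(tert-butyldimethylsilyl)oxy]-2,4,6,8,10,12-hexamethyl-14-phenyltetradeca-2,7,9,11,13-pentaenoate
Conditions: 26 (3 equiv), PhMe, 70–80 °C, dark
Reagents that add atoms: ylide 26, C=CCOC(=O)C(C)=P(c1ccccc1)(c1ccccc1)c1ccccc1
Why: Stabilised-ylide Wittig reaction gives the (E)-2-methyl enoate dienophile; any cycloadduct formed early is simply carried forward.

Step 18
Reactants: 27
Product: 28 allyl (1S,2S,3S,3aR,4R,5S,7aR)-2-[(tert-butyldimethylsilyl)oxy]-1,3,4,5,7-pentamethyl-5-[(1E,3E)-2-methyl-4-phenylbuta-1,3-dien-1-yl]-2,3,3a,4,5,7a-hexahydro-1H-indene-4-carboxylate (trans-fused; 1-Me and 3-Me trans)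
Conditions: PhMe (5 mM), BHT (10 mol %), 120 °C, sealed tube, dark
Reagents that add atoms: none
Why: Intramolecular Diels–Alder reaction in which the E,E-diene and E-dienophile geometries fix the C10/C2/C3/C7 relationships; the ester-endo, trans-fused transition state is the only one in which both allylic centres (C4, C6) keep their hydrogen eclipsed with the neighbouring alkene (A1,3 control), so 6-Me ends cis to H-7 and the absolute configuration is relayed from C4/C6.

Step 19
Reactants: 28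
Product: 29 allyl (1S,2S,3S,3aR,4R,5S,7aR)-2-hydroxy-1,3,4,5,7-pentamethyl-5-[(1E,3E)-2-methyl-4-phenylbuta-1,3-dien-1-yl]-2,3,3a,4,5,7a-hexahydro-1H-indene-4-carboxylate
Conditions: TBAF (5 equiv), THF, 50 °C
Reagents that add atoms: none
Why: Fluoride desilylation; the neopentyl allyl ester is too hindered to be attacked, and the hydroxyl and ester lie on opposite faces so no lactone forms.

Step 20
Reactants: 29
Product: 30 allyl (1R,3aR,4R,5S,7aS)-1,3,4,5,7-pentamethyl-5-[(1E,3E)-2-methyl-4-phenylbuta-1,3-dien-1-yl]-3a,4,5,7a-tetrahydro-1H-indene-4-carboxylate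
Conditions: Burgess reagent (3 equiv), PhMe, 70 °C
Reagents that add atoms: none
Why: Burgess dehydration is a syn (Ei) elimination; the C5 oxygen is cis only to H-4 (H-6 is trans), so the alkene forms only as C4=C5, removing the two temporary stereocentres.

Step 21
Reactants: 30
Product: 31 27-nor-zyggomphic acid B, (1R,3aR,4R,5S,7aS)-1,3,4,5,7-pentamethyl-5-[(1E,3E)-2-methyl-4-phenylbuta-1,3-dien-1-yl]-3a,4,5,7a-tetrahydro-1H-indene-4-carboxylic acid
Conditions: Pd(PPh3)4 (5 mol %), morpholine, THF, rt; citric acid work-up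
Reagents that add atoms: none
Why: Tsuji–Trost deallylation cleaves at the allyl C–O bond, so the extreme hindrance at the quaternary carboxyl carbon is irrelevant and no alkene is isomerised.

## Compound list

1 | 2-methylpropane-1,3-diol | CC(CO)CO | starting material
2 | vinyl acetate | CC(=O)OC=C | starting material
3 | (S)-3-hydroxy-2-methylpropyl acetate | OC[C@H](C)COC(C)=O | intermediate
4 | tert-butyldimethylsilyl chloride | CC(C)(C)[Si](C)(C)Cl | starting material (reagent)
5 | (R)-3-(TBSO)-2-methylpropyl acetate | CC(C)(C)[Si](C)(C)OC[C@H](C)COC(C)=O | intermediate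
6 | (R)-3-(TBSO)-2-methylpropan-1-ol | CC(C)(C)[Si](C)(C)OC[C@H](C)CO | intermediate
7 | (S)-3-(TBSO)-2-methylpropanal | CC(C)(C)[Si](C)(C)OC[C@H](C)C=O | intermediate
8 | (E)-crotylboronic acid pinacol ester | C/C=C/CB1OC(C)(C)C(C)(C)O1 | starting material
9 | (2S,3S,4S)-1-(TBSO)-2,4-dimethylhex-5-en-3-ol | CC(C)(C)[Si](C)(C)OC[C@H](C)[C@@H](O)[C@@H](C)C=C | intermediate
10 | tert-butyldimethylsilyl triflate | CC(C)(C)[Si](C)(C)OS(=O)(=O)C(F)(F)F | starting material (reagent)
11 | (3S,4S,5S)-4,6-bis(TBSO)-3,5-dimethylhex-1-ene | CC(C)(C)[Si](C)(C)OC[C@H](C)[C@@H](O[Si](C)(C)C(C)(C)C)[C@@H](C)C=C | intermediate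
12 | (2R,3R,4S)-3,5-bis(TBSO)-2,4-dimethylpentanal | CC(C)(C)[Si](C)(C)OC[C@H](C)[C@@H](O[Si](C)(C)C(C)(C)C)[C@@H](C)C=O | intermediate
13 | ethyl 2-(triphenylphosphoranylidene)propanoate | CCOC(=O)C(C)=P(c1ccccc1)(c1ccccc1)c1ccccc1 | starting material
14 | ethyl (2E,4S,5S,6S)-5,7-bis(TBSO)-2,4,6-trimethylhept-2-enoate | CC(C)(C)[Si](C)(C)OC[C@H](C)[C@@H](O[Si](C)(C)C(C)(C)C)[C@@H](C)/C=C(\C)C(=O)OCC | intermediate
15 | (2E,4S,5S,6S)-5,7-bis(TBSO)-2,4,6-trimethylhept-2-en-1-ol | CC(C)(C)[Si](C)(C)OC[C@H](C)[C@@H](O[Si](C)(C)C(C)(C)C)[C@@H](C)/C=C(\C)CO | intermediate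
16 | (2E,4S,5S,6S)-5,7-bis(TBSO)-2,4,6-trimethylhept-2-enal | CC(C)(C)[Si](C)(C)OC[C@H](C)[C@@H](O[Si](C)(C)C(C)(C)C)[C@@H](C)/C=C(\C)C=O | intermediate
17 | 2-(triphenylphosphoranylidene)propanal | CC(C=O)=P(c1ccccc1)(c1ccccc1)c1ccccc1 | starting material
18 | (2E,4E,6S,7S,8S)-7,9-bis(TBSO)-2,4,6,8-tetramethylnona-2,4-dienal | CC(C)(C)[Si](C)(C)OC[C@H](C)[C@@H](O[Si](C)(C)C(C)(C)C)[C@@H](C)/C=C(\C)/C=C(\C)C=O | intermediate
19 | (2E,4E,6E,8S,9S,10S)-9,11-bis(TBSO)-2,4,6,8,10-pentamethylundeca-2,4,6-trienal | CC(C)(C)[Si](C)(C)OC[C@H](C)[C@@H](O[Si](C)(C)C(C)(C)C)[C@@H](C)/C=C(\C)/C=C(\C)/C=C(\C)C=O | intermediate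
20 | diethyl benzylphosphonate | CCOP(=O)(Cc1ccccc1)OCC | starting material
21 | [(1E,3E,5E,7E,9S,10S,11S)-10,12-bis(TBSO)-3,5,7,9,11-pentamethyldodeca-1,3,5,7-tetraen-1-yl]benzene | CC(C)(C)[Si](C)(C)OC[C@H](C)[C@@H](O[Si](C)(C)C(C)(C)C)[C@@H](C)/C=C(\C)/C=C(\C)/C=C(\C)/C=C/c1ccccc1 | intermediate
22 | (2S,3S,4S,5E,7E,9E,11E)-3-(TBSO)-2,4,6,8,10-pentamethyl-12-phenyldodeca-5,7,9,11-tetraen-1-ol | OC[C@H](C)[C@@H](O[Si](C)(C)C(C)(C)C)[C@@H](C)/C=C(\C)/C=C(\C)/C=C(\C)/C=C/c1ccccc1 | intermediate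
23 | (2R,3S,4S,5E,7E,9E,11E)-3-(TBSO)-2,4,6,8,10-pentamethyl-12-phenyldodeca-5,7,9,11-tetraenal | O=C[C@H](C)[C@@H](O[Si](C)(C)C(C)(C)C)[C@@H](C)/C=C(\C)/C=C(\C)/C=C(\C)/C=C/c1ccccc1 | intermediate
24 | allyl (triphenylphosphoranylidene)acetate | C=CCOC(=O)C=P(c1ccccc1)(c1ccccc1)c1ccccc1 | starting material
25 | iodomethane | CI | starting material (reagent)
26 | allyl 2-(triphenylphosphoranylidene)propanoate | C=CCOC(=O)C(C)=P(c1ccccc1)(c1ccccc1)c1ccccc1 | intermediate
27 | allyl (2E,4S,5S,6S,7E,9E,11E,13E)-5-(TBSO)-2,4,6,8,10,12-hexamethyl-14-phenyltetradeca-2,7,9,11,13-pentaenoate | C=CCOC(=O)/C(C)=C/[C@H](C)[C@@H](O[Si](C)(C)C(C)(C)C)[C@@H](C)/C=C(\C)/C=C(\C)/C=C(\C)/C=C/c1ccccc1 | intermediate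
28 | allyl (1S,2S,3S,3aR,4R,5S,7aR)-2-(TBSO)-1,3,4,5,7-pentamethyl-5-[(1E,3E)-2-methyl-4-phenylbuta-1,3-dienyl]-2,3,3a,4,5,7a-hexahydro-1H-indene-4-carboxylate | CC1=C[C@](C)(/C=C(C)/C=C/c2ccccc2)[C@](C)(C(=O)OCC=C)[C@H]2[C@H](C)[C@@H](O[Si](C)(C)C(C)(C)C)[C@@H](C)[C@H]12 | intermediate
29 | allyl (1S,2S,3S,3aR,4R,5S,7aR)-2-hydroxy-1,3,4,5,7-pentamethyl-5-[(1E,3E)-2-methyl-4-phenylbuta-1,3-dienyl]-2,3,3a,4,5,7a-hexahydro-1H-indene-4-carboxylate | CC1=C[C@](C)(/C=C(C)/C=C/c2ccccc2)[C@](C)(C(=O)OCC=C)[C@H]2[C@H](C)[C@@H](O)[C@@H](C)[C@H]12 | intermediate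
30 | allyl (1R,3aR,4R,5S,7aS)-1,3,4,5,7-pentamethyl-5-[(1E,3E)-2-methyl-4-phenylbuta-1,3-dienyl]-3a,4,5,7a-tetrahydro-1H-indene-4-carboxylate | CC1=C[C@](C)(/C=C(C)/C=C/c2ccccc2)[C@](C)(C(=O)OCC=C)[C@H]2C(C)=C[C@@H](C)[C@H]12 | intermediate
31 | 27-nor-zyggomphic acid B | CC1=C[C@](C)(/C=C(C)/C=C/c2ccccc2)[C@](C)(C(=O)O)[C@H]2C(C)=C[C@@H](C)[C@H]12 | target

(TBSO = tert-butyldimethylsilyloxy.)

## Summary

Total steps: 21. Longest linear sequence: 20 (steps 1–15 and 17–21); step 16 is a one-step reagent branch.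

Steps most likely to fail, each with a fallback that changes the approach:

1. **Step 18 (IMDA).** A trisubstituted enoate must add to a diene with a Z-methyl terminus and create two adjacent quaternary carbons, so it may need temperatures that degrade the polyene or give endo/exo mixtures. Fallback: make the dienophile an α-methyl enal instead (Wittig of 23 with ylide 17), run the cycloaddition with Me2AlCl at low temperature, and generate the acid at the very end by Pinnick oxidation of the neopentyl aldehyde, dropping the allyl ester.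

2. **Step 20 (Burgess dehydration).** The hindered cyclopentanol may give carbamate or leak into E1 pathways (hydride shift, elimination toward C6). Fallback: redesign the tether as a C4 ketone with a C5 methylene (a 4-oxo-2-enoate dienophile, with no C4/C5 stereocentres). After the IMDA, form the kinetic enol triflate toward C5 (KHMDS, PhNTf2) and install the C4 methyl by Fe(acac)3/MeMgBr or Pd/Me4Sn cross-coupling.

3. **Step 5 (catalytic crotylboration).** Diastereoselectivity on the β-silyloxy aldehyde may be insufficient, and 7 can epimerise. Fallback: build C5–C6 by a substrate-controlled anti-aldol instead: the E-boron enolate of an aryl propionate (Cy2BOTf, Et3N) adds to 7 under Felkin control to give the same triad with C7 as an ester. Silylation and DIBAL then deliver 12 without ozonolysis.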